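(Readings and results are simulated for an exercise; noise was put on by code.)

A closed flask starts with its substrate at full strength while a steady tank holds it low, so I reckoned vessel, charge and time by the share of substrate that self-condensation takes.

| setting | Saturday's | Tuesday's | north-west | north |
|---|---|---|---|---|
| substrate | 2.2 M | 1.1 M | 2.2 M | 2.2 M |
| remark | run made earlier | run made earlier | a single well-mixed tank run continuously and read at steady state, 12 h in it on average | a closed flask charged with all of it at once and left for 12 h |
| time |  |  |  | 12 h |

| run | time / h | intermediate A / % | target / % | substrate / % |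
|---|---|---|---|---|
| Saturday's | 1.00 | 40.3 | 0 | 35.8 |
| Saturday's | 1.50 | 50.0 | 0.4 | 24.9 |
| Saturday's | 2.50 | 58.3 | 1.1 | 12.2 |
| Saturday's | 4.00 | 59.8 | 2.8 | 3.0 |
| Saturday's | 8.00 | 51.2 | 8.9 | 0.5 |
| Saturday's | 12.0 | 42.2 | 14.4 | 0.4 |
| Tuesday's | 2.00 | 61.9 | 0.3 | 20.2 |
| Tuesday's | 4.00 | 68.9 | 1.5 | 5.2 |
| Tuesday's | 6.00 | 64.8 | 5.8 | 1.7 |
| Tuesday's | 8.00 | 59.5 | 9.2 | 0.1 |
| Tuesday's | 10.0 | 52.6 | 12.6 | 0 |
| Tuesday's | 12.0 | 46.7 | 14.1 | 0 |

(each reading ± 0.5 percentage points)

* the set-up with the highest amount of intermediate A at the outlet or at the end, in percent of the substrate put in ("none" if the first two lie within 2 percentage points) (north-west / north / none)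
* amount of intermediate A at the outlet or at the end, in percent of the substrate put in, north-west
* amount of intermediate A at the outlet or at the end, in percent of the substrate put in, north

- a species is counted by the substrate in it: one self-condensation product counts as two
- the stated concentrations are those of everything mixed, before any reaction; amounts are the same in each set-up
- on the list of suspects stand: substrate -> intermediate A; intermediate A -> intermediate B; intermediate B <-> target; 2 substrate -> self-condensation product; intermediate B -> decomposed reagent
- the earlier runs were made in a closed, stirred flask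

Time came first. On Tuesday, with substrate at 1.7 %, intermediate A fell from 64.8 % at 6.00 h to 46.7 % at 12.0 h, a decay of 0.0546 h⁻¹.

Charge came next. I took Tuesday's substrate loss between 2.00 h and 4.00 h, 0.679 h⁻¹, as the first-order rate to intermediate A. Saturday's substrate, at twice the charge, stood at 24.9 % after 1.50 h, less than the 36.1 % that rate gives. That gap gives the condensation ratio (a selectivity factor), the starting rate of substrate use by self-condensation over that to intermediate A: 0.707, read at Saturday's charge and taken as proportional to charge. In a closed flask the share reaching intermediate A is the logarithm of one plus the ratio, divided by the ratio, so the toll is 24.4 %. North repeats Saturday's recipe, so I expected its 42.2 %.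

Last came the vessel. The north-west balance leaves 10.3 % substrate, cutting the toll to 16.3 %. With decay over the average 12 h, I reckoned 50.5 %.

The forecast gave north-west, 50 % against 42.5 % for north, since “the tank holds substrate low”. The simulation gave north-west, 50.3 % against 41.4 %.

    substrate → intermediate A (k = 1.91 × 10⁻⁴ s⁻¹)
    intermediate A → intermediate B (k = 1.53 × 10⁻⁵ s⁻¹)
    intermediate B ⇌ target (K = 2.80, k = 6.51 × 10⁻⁵ s⁻¹)
    2 substrate → self-condensation product (k = 3.27 × 10⁻⁵ L mol⁻¹ s⁻¹)
    intermediate B → decomposed reagent (k = 3.92 × 10⁻⁵ s⁻¹)

North's toll of 24.4 % stands beside 25.5 % of self-condensation product at 12.0 h. The neighbouring flask is north with 0.55 M of substrate, a quarter of the charge, so its ratio is 0.177 and its toll 7.92 %. Holding the time and decay, I scaled north's 41.4 % by what each toll leaves and got 50.4 %. At 12.0 h, the neighbouring flask held 8.38 % of self-condensation product and 51.2 % of intermediate A.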